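**Retrosynthetic overview**
- Feature: ring A is a guaiacol in which C5, C6 (OMe), C7 (OH) and C8 are the four carbons of 3-methoxybut-3-en-2-one. On ring B the C1 aryl, C2 ester and C3 hydroxymethyl groups are all-trans, so all-equatorial, and C1 and C2 become epimerisable once C8a is a ketone.
- Key disconnection: C4a–C5 (enamine Michael addition) and C8–C8a (aldol condensation), followed by loss of H2. This leads from the aryltetralin back to an all-trans 2-aryl-3-(methoxycarbonyl)-4-(benzyloxymethyl)cyclohexanone.
- That ketone comes from (S)-4-(benzyloxymethyl)cyclohex-2-enone, itself made by chiral lithium amide desymmetrisation and Saegusa–Ito oxidation. The sequence is α-iodination/Suzuki coupling (C1–aryl), anti conjugate vinylation (C2), oxidative cleavage of vinyl to CO2Me, and a closing base equilibration.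
- Ring order: ring B is bought as the cyclohexanone, the pendant aryl ring is coupled on, and ring A is annulated and aromatised last. One hydrogenolysis frees the two remaining hydroxyl groups.

Key step: step 13

Numbering: the tetralin locants of the target (C1–C4, C4a, C5–C8, C8a) are used for all intermediates.
Assumption: lithium (R,R)-bis(1-phenylethyl)amide is taken to deprotonate the 4-(benzyloxymethyl) ketone in the same sense as 4-tert-butylcyclohexanone, giving the (S)-enol silane. If the sense proved opposite, the (S,S)-amine would be used.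

Step 1
Reactants: 1 4-(hydroxymethyl)cyclohexan-1-one
Product: 2 4-[(benzyloxy)methyl]cyclohexan-1-one
Conditions: BnOC(=NH)CCl3 (1.3 equiv), TfOH (5 mol %), CH2Cl2/cyclohexane, 0 °C → rt
Reagents that add atoms: benzyl 2,2,2-trichloroacetimidate, N=C(OCc1ccccc1)C(Cl)(Cl)Cl
Why: Acid-catalysed O-benzylation with a trichloroacetimidate works on base-sensitive hydroxy ketones because no enolate is formed, and benzyl is chosen because it withstands the hot acidic media of step 13 and leaves together with the aryl benzyl ether in step 14.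

Step 2
Reactants: 2 4-[(benzyloxy)methyl]cyclohexan-1-one
Product: 4 {[(4S)-4-[(benzyloxy)methyl]cyclohex-1-en-1-yl]oxy}trimethylsilane, via lithium enolate 3 (not isolated)
Conditions: (R,R)-bis(1-phenylethyl)amine, n-BuLi, THF, −78 → 0 °C; cool to −100 °C, TMSCl, then slow addition of 2
Reagents that add atoms: chlorotrimethylsilane, C[Si](C)(C)Cl
Why: Enantioselective deprotonation of a prochiral 4-substituted cyclohexanone by a C2-symmetric chiral lithium amide with in situ silylation removes one of the two enantiotopic axial α-protons of the chair with equatorial CH2OBn, which makes C3 the S stereocentre and marks C1 as the enol carbon.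

Step 3
Reactants: 4 {[(4S)-4-[(benzyloxy)methyl]cyclohex-1-en-1-yl]oxy}trimethylsilane
Product: 5 (4S)-4-[(benzyloxy)methyl]cyclohex-2-en-1-one
Conditions: Pd(OAc)2 (10 mol %), O2 (1 atm), DMSO, 25–40 °C
Reagents that add atoms: none
Why: In this Saegusa–Ito oxidation (catalytic O2/DMSO form) the palladium enolate made from the enol silane loses the β-hydride at C2, so the C1=C2 double bond appears only on the side chosen in step 2 and C3 is untouched.

Step 4
Reactants: 5 (4S)-4-[(benzyloxy)methyl]cyclohex-2-en-1-one
Product: 6 (4S)-4-[(benzyloxy)methyl]-2-iodocyclohex-2-en-1-one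
Conditions: I2 (1.5 equiv), pyridine/CH2Cl2 1:1, 0 °C → rt
Reagents that add atoms: iodine, II
Why: α-Iodination of a cyclic enone proceeds by reversible conjugate addition of pyridine, iodination of the enolate and elimination (a Baylis–Hillman-type sequence), in a weakly basic medium that does not remove the γ-proton at C3.

Step 5
Reactants: 7 4-bromo-2-methoxyphenol
Product: 8 1-(benzyloxy)-4-bromo-2-methoxybenzene
Conditions: BnBr, K2CO3, acetone, reflux
Reagents that add atoms: benzyl bromide, BrCc1ccccc1
Why: This is a Williamson ether synthesis on a phenoxide, in which the aryl bromide is inert.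

Step 6
Reactants: 8 1-(benzyloxy)-4-bromo-2-methoxybenzene
Product: 10 [4-(benzyloxy)-3-methoxyphenyl]boronic acid, via aryllithium 9 (not isolated)
Conditions: n-BuLi, THF, −78 °C; B(Oi-Pr)3, −78 °C → rt; 2 M HCl
Reagents that add atoms: triisopropyl borate, CC(C)OB(OC(C)C)OC(C)C; water, O
Why: In this standard lithiation–borylation, bromine–lithium exchange at −78 °C is faster than any attack on the benzyl ether, and the aryllithium is trapped by the borate and hydrolysed to the boronic acid.

Step 7
Reactants: 6 (4S)-4-[(benzyloxy)methyl]-2-iodocyclohex-2-en-1-one; 10 [4-(benzyloxy)-3-methoxyphenyl]boronic acid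
Product: 11 (4S)-2-[4-(benzyloxy)-3-methoxyphenyl]-4-[(benzyloxy)methyl]cyclohex-2-en-1-one
Conditions: PdCl2(PhCN)2 (5 mol %), AsPh3 (10 mol %), Ag2O (1.6 equiv), THF/H2O 8:1, rt
Reagents that add atoms: none
Why: Suzuki–Miyaura coupling of a 2-iodoenone with an electron-rich arylboronic acid under Ag2O/AsPh3 promotion runs at room temperature, places the aryl group on C1 with no regiochemical ambiguity, and avoids hot carbonate that could racemise C3 through the dienolate.

Step 8
Reactants: 11 (4S)-2-[4-(benzyloxy)-3-methoxyphenyl]-4-[(benzyloxy)methyl]cyclohex-2-en-1-one; 12 vinylmagnesium bromide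
Product: 14 (2R,3R,4S)-2-[4-(benzyloxy)-3-methoxyphenyl]-4-[(benzyloxy)methyl]-3-vinylcyclohexan-1-one, via enol silane 13 (not isolated)
Conditions: CuI·2LiCl (10 mol %), TMSCl (2 equiv), THF, −78 → −30 °C; then K2CO3 (cat.), MeOH, rt
Reagents that add atoms: none
Why: Copper-catalysed, TMSCl-accelerated conjugate addition of the Grignard reagent delivers vinyl to C2 anti to the CH2OBn group on C3 (the trans-3,4 outcome typical of 4-substituted cyclohexenones), and K2CO3/MeOH cleaves the enol silane and equilibrates the acidic benzylic C1 to the equatorial aryl, giving the all-trans ketone.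

Step 9
Reactants: 14 (2R,3R,4S)-2-[4-(benzyloxy)-3-methoxyphenyl]-4-[(benzyloxy)methyl]-3-vinylcyclohexan-1-one
Product: 16 (1R,2R,6S)-2-[4-(benzyloxy)-3-methoxyphenyl]-6-[(benzyloxy)methyl]-3-oxocyclohexane-1-carbaldehyde, via diol 15 (not isolated)
Conditions: OsO4 (2 mol %), NaIO4 (4 equiv), 2,6-lutidine (2 equiv), 1,4-dioxane/H2O 3:1, rt
Reagents that add atoms: osmium tetroxide (catalytic oxygen carrier), O=[Os](=O)(=O)=O; sodium periodate, [Na+].[O-]I(=O)(=O)=O
Why: In the Lemieux–Johnson oxidation OsO4 dihydroxylates only the terminal alkene and NaIO4 cleaves the diol, leaving the electron-rich arene, the ketone and both benzyl ethers alone, which ozone would not guarantee.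

Step 10
Reactants: 16 (1R,2R,6S)-2-[4-(benzyloxy)-3-methoxyphenyl]-6-[(benzyloxy)methyl]-3-oxocyclohexane-1-carbaldehyde
Product: 17 (1R,2R,6S)-2-[4-(benzyloxy)-3-methoxyphenyl]-6-[(benzyloxy)methyl]-3-oxocyclohexane-1-carboxylic acid
Conditions: NaClO2, NaH2PO4, 2-methylbut-2-ene, t-BuOH/H2O, 0 °C → rt
Reagents that add atoms: sodium chlorite, [Na+].[O-]Cl=O
Why: The Pinnick oxidation converts the aldehyde into the acid at mildly acidic pH without touching C1 or C2, and 2-methylbut-2-ene traps HOCl so that the electron-rich ring is not chlorinated.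

Step 11
Reactants: 17 (1R,2R,6S)-2-[4-(benzyloxy)-3-methoxyphenyl]-6-[(benzyloxy)methyl]-3-oxocyclohexane-1-carboxylic acid
Product: 18 methyl (1R,2R,6S)-2-[4-(benzyloxy)-3-methoxyphenyl]-6-[(benzyloxy)methyl]-3-oxocyclohexane-1-carboxylate
Conditions: MeI, KHCO3, DMF, rt; then NaOMe (0.2 equiv), MeOH, 0 °C → rt
Reagents that add atoms: iodomethane, CI
Why: Carboxylate O-alkylation (SN2 on MeI) uses a base too weak to enolise the ketone, and catalytic NaOMe then equilibrates C1 (α to the ketone) and C2 (α to the ester) against the fixed C3, so that any cis isomer carried from steps 8–10 drains into the all-equatorial ketone.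

Step 12
Reactants: 19 3,3-dimethoxybutan-2-one
Product: 20 3-methoxybut-3-en-2-one
Conditions: KHSO4 (cat.), hydroquinone (trace), neat, 140–160 °C with MeOH distilled off; fractional distillation, stored cold
Reagents that add atoms: none
Why: Acid-catalysed cracking of a dimethyl ketal to the methyl enol ether is driven by removal of methanol, and only the C4 methyl group can lose the proton because the other neighbour of the ketal carbon is the carbonyl carbon.

Step 13
Reactants: 18 methyl (1R,2R,6S)-2-[4-(benzyloxy)-3-methoxyphenyl]-6-[(benzyloxy)methyl]-3-oxocyclohexane-1-carboxylate; 20 3-methoxybut-3-en-2-one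
Product: 24 methyl (1R,2S,3S)-1-[4-(benzyloxy)-3-methoxyphenyl]-3-[(benzyloxy)methyl]-7-hydroxy-6-methoxy-1,2,3,4-tetrahydronaphthalene-2-carboxylate, via enamine 21 (not isolated), via 1,5-diketone 22 (not isolated), via methoxy-octalone 23 (not isolated)
Conditions: pyrrolidine (3 equiv), TsOH·H2O (2 mol %), PhMe, Dean–Stark, reflux, then evaporate; 20 (1.5 equiv), 1,4-dioxane, reflux; AcOH/NaOAc/H2O, reflux; aqueous wash and solvent switch, crude 23 carried on; Pd(CF3CO2)2 (5 mol %), 2-(dimethylamino)pyridine (10 mol %), TsOH·H2O (20 mol %), O2 (1 atm), DMSO, 80 °C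
Reagents that add atoms: none
Why: The closest known reaction types are the Stork enamine Robinson annulation of 2-substituted cyclohexanones with vinyl ketones and the Pd-catalysed aerobic dehydrogenation of cyclohexenones to phenols. Regioselectivity is the first need: allylic 1,3-strain between the pyrrolidine ring and the C1 aryl group keeps the double bond of enamine 21 at C8a=C4a, so C4a and not the more acidic benzylic C1 (the site a metal enolate would use) adds to the CH2 terminus of 20 and forms C4a–C5. After hydrolysis to 22 the methyl carbon C8 closes ring A on the C8a carbonyl by a pyrrolidinium acetate-catalysed 6-(enolexo)-exo-trig aldol addition, and loss of water makes this closure irreversible while the bridged ketol from attack of C1 on C7 can only revert. No lasting stereocentre is created, since C4a and C6 of 23 are epimer mixtures that vanish on aromatisation; C1 is labile throughout 21–23 (α to the iminium or ketone, then γ to the enone), so it is not expected to be retained but to settle in 23 under the hot buffer in the thermodynamic arrangement with aryl, ester and CH2OBn all equatorial on ring B, anchored by the untouched C2 and C3, before aromatisation freezes it. Divalent palladium then forms the enolate of 23 at C6, β-hydride elimination from C5 gives a cross-conjugated dienone that tautomerises by loss of H4a to the C7 phenol, and O2 returns zerovalent palladium to the cycle, so the C6-OMe/C7-OH pattern is dictated by 20 and needs no selective methylation. Benzyl ethers are carried here because hot aqueous acetic acid and TsOH in DMSO would strip a primary silyl ether and let the freed alcohol lactonise onto the C2 ester.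

Step 14
Reactants: 24 methyl (1R,2S,3S)-1-[4-(benzyloxy)-3-methoxyphenyl]-3-[(benzyloxy)methyl]-7-hydroxy-6-methoxy-1,2,3,4-tetrahydronaphthalene-2-carboxylate
Product: 25 methyl (1R,2S,3S)-7-hydroxy-1-(4-hydroxy-3-methoxyphenyl)-3-(hydroxymethyl)-6-methoxy-1,2,3,4-tetrahydronaphthalene-2-carboxylate
Conditions: H2 (1 atm), 10% Pd/C, EtOAc/MeOH 1:1, rt
Reagents that add atoms: none
Why: Catalytic hydrogenolysis removes the aryl and the alkyl benzyl ether in one neutral operation, touches no stereocentre, and by avoiding acid, base and fluoride keeps the γ-hydroxy ester from closing to the trans-fused lactone.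

**Compound list**
1 | 4-(hydroxymethyl)cyclohexan-1-one | O=C1CCC(CO)CC1 | starting material
2 | 4-[(benzyloxy)methyl]cyclohexan-1-one | O=C1CCC(COCc2ccccc2)CC1 | intermediate
3 | lithium (4S)-4-[(benzyloxy)methyl]cyclohex-1-en-1-olate | [Li]OC1=CC[C@@H](COCc2ccccc2)CC1 | intermediate
4 | {[(4S)-4-[(benzyloxy)methyl]cyclohex-1-en-1-yl]oxy}trimethylsilane | C[Si](C)(C)OC1=CC[C@@H](COCc2ccccc2)CC1 | intermediate
5 | (4S)-4-[(benzyloxy)methyl]cyclohex-2-en-1-one | O=C1C=C[C@@H](COCc2ccccc2)CC1 | intermediate
6 | (4S)-4-[(benzyloxy)methyl]-2-iodocyclohex-2-en-1-one | O=C1C(I)=C[C@@H](COCc2ccccc2)CC1 | intermediate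
7 | 4-bromo-2-methoxyphenol | COc1cc(Br)ccc1O | starting material
8 | 1-(benzyloxy)-4-bromo-2-methoxybenzene | COc1cc(Br)ccc1OCc1ccccc1 | intermediate
9 | [4-(benzyloxy)-3-methoxyphenyl]lithium | [Li]c1ccc(OCc2ccccc2)c(OC)c1 | intermediate
10 | [4-(benzyloxy)-3-methoxyphenyl]boronic acid | COc1cc(B(O)O)ccc1OCc1ccccc1 | intermediate
11 | (4S)-2-[4-(benzyloxy)-3-methoxyphenyl]-4-[(benzyloxy)methyl]cyclohex-2-en-1-one | O=C1C(c2ccc(OCc3ccccc3)c(OC)c2)=C[C@@H](COCc2ccccc2)CC1 | intermediate
12 | vinylmagnesium bromide | C=C[Mg]Br | starting material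
13 | {[(3R,4S)-2-[4-(benzyloxy)-3-methoxyphenyl]-4-[(benzyloxy)methyl]-3-vinylcyclohex-1-en-1-yl]oxy}trimethylsilane | C[Si](C)(C)OC1=C(c2ccc(OCc3ccccc3)c(OC)c2)[C@H](C=C)[C@@H](COCc2ccccc2)CC1 | intermediate
14 | (2R,3R,4S)-2-[4-(benzyloxy)-3-methoxyphenyl]-4-[(benzyloxy)methyl]-3-vinylcyclohexan-1-one (all-trans) | C=C[C@@H]1[C@@H](COCc2ccccc2)CCC(=O)[C@H]1c1ccc(OCc2ccccc2)c(OC)c1 | intermediate
15 | (2R,3R,4S)-2-[4-(benzyloxy)-3-methoxyphenyl]-4-[(benzyloxy)methyl]-3-(1,2-dihydroxyethyl)cyclohexan-1-one (carbinol epimers) | OCC(O)[C@@H]1[C@@H](COCc2ccccc2)CCC(=O)[C@H]1c1ccc(OCc2ccccc2)c(OC)c1 | intermediate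
16 | (1R,2R,6S)-2-[4-(benzyloxy)-3-methoxyphenyl]-6-[(benzyloxy)methyl]-3-oxocyclohexane-1-carbaldehyde | O=C[C@@H]1[C@@H](COCc2ccccc2)CCC(=O)[C@H]1c1ccc(OCc2ccccc2)c(OC)c1 | intermediate
17 | (1R,2R,6S)-2-[4-(benzyloxy)-3-methoxyphenyl]-6-[(benzyloxy)methyl]-3-oxocyclohexane-1-carboxylic acid | OC(=O)[C@@H]1[C@@H](COCc2ccccc2)CCC(=O)[C@H]1c1ccc(OCc2ccccc2)c(OC)c1 | intermediate
18 | methyl (1R,2R,6S)-2-[4-(benzyloxy)-3-methoxyphenyl]-6-[(benzyloxy)methyl]-3-oxocyclohexane-1-carboxylate (all-trans, key-step precursor) | COC(=O)[C@@H]1[C@@H](COCc2ccccc2)CCC(=O)[C@H]1c1ccc(OCc2ccccc2)c(OC)c1 | intermediate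
19 | 3,3-dimethoxybutan-2-one | CC(=O)C(C)(OC)OC | starting material
20 | 3-methoxybut-3-en-2-one | C=C(OC)C(C)=O | intermediate
21 | pyrrolidine enamine of 18 (double bond C8a=C4a; C2 and C3 as in 18, C1 labile) | COC(=O)[C@@H]1[C@@H](COCc2ccccc2)CC=C(N2CCCC2)C1c1ccc(OCc2ccccc2)c(OC)c1 | intermediate
22 | 1,5-diketone: 18 bearing a 2-methoxy-3-oxobutyl group on C4a (C2 and C3 as in 18; C1, C4a, C6 epimer mixtures) | COC(=O)[C@@H]1[C@@H](COCc2ccccc2)CC(CC(OC)C(C)=O)C(=O)C1c1ccc(OCc2ccccc2)c(OC)c1 | intermediate
23 | 6-methoxy-7-oxo-Δ8(8a)-octalin with C1 aryl, C2 ester and C3 CH2OBn all-trans (C4a and C6 epimer mixtures) | COC(=O)[C@@H]1[C@@H](COCc2ccccc2)CC2CC(OC)C(=O)C=C2[C@H]1c1ccc(OCc2ccccc2)c(OC)c1 | intermediate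
24 | methyl (1R,2S,3S)-1-[4-(benzyloxy)-3-methoxyphenyl]-3-[(benzyloxy)methyl]-7-hydroxy-6-methoxy-1,2,3,4-tetrahydronaphthalene-2-carboxylate | COC(=O)[C@@H]1[C@@H](COCc2ccccc2)Cc2cc(OC)c(O)cc2[C@H]1c1ccc(OCc2ccccc2)c(OC)c1 | intermediate
25 | methyl (1R,2S,3S)-7-hydroxy-1-(4-hydroxy-3-methoxyphenyl)-3-(hydroxymethyl)-6-methoxy-1,2,3,4-tetrahydronaphthalene-2-carboxylate | COC(=O)[C@@H]1[C@@H](CO)Cc2cc(OC)c(O)cc2[C@H]1c1ccc(O)c(OC)c1 | target

**Step count**
- Total step count: 14.
- Longest linear sequence: 11 steps (1–4, 7–11, 13, 14).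

**Steps most likely to fail**

Step 13.
- What may go wrong: the methoxy group of 20 pushes electron density onto the very CH2 carbon that C4a must attack. Conjugate addition may therefore be outrun by polymerisation of the acceptor or by simple return of the ketone on hydrolysis. A second process to watch is aromatisation of part of the material while the C1 aryl group is still axial.
- Fallback (sets out from 18, comes back at 23): enamine 21 is made as before and treated with but-3-en-2-one, the standard acceptor of this annulation. The acetate buffer then gives the 6-demethoxy octalone F1, which is isolated. Kinetic deprotonation at C6 (LiHMDS, TMSCl, THF, −78 °C) gives the cross-conjugated silyloxydiene F2. Rubottom oxidation (mCPBA, NaHCO3, CH2Cl2, then citric acid in MeOH) gives the 6-hydroxy enone F3. O-Methylation (MeOTf, 2,6-di-tert-butylpyridine, CH2Cl2) gives 23, now as an isolated compound. It is dehydrogenated with Pd(CF3CO2)2/O2 as in the last stage of step 13 to reach 24. Methylating before aromatisation keeps the C6 and C7 oxygen atoms differentiated.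

Step 8.
- What may go wrong: the α-aryl group is twisted out of the enone plane and, together with the C3 substituent, shields C2. 1,2-Addition of the Grignard reagent or recovery of 11 may then compete.
- Fallback (sets out from 5, comes back at 14): the order of bond formation is reversed. The same copper-catalysed vinylation with 12 and TMSCl is run on the unhindered enone 5, and the regiodefined enol silane F4 is isolated. Pd-catalysed α-arylation of this enol silane with bromide 8 (Pd(OAc)2, P(t-Bu)3, Bu3SnF, PhMe, 85 °C, through the tin enolate) forms the C1–aryl bond at the carbon marked by the enol silane. K2CO3/MeOH then equilibrates C1 and gives 14. Steps 4, 6 and 7 fall away.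

Step 2.
- What may go wrong: discrimination between the enantiotopic α-protons may be incomplete. Nothing later in the route removes the minor enantiomer, because all further stereocentres are relayed from C3.
- Fallback (sets out from 17, comes back at 17): classical resolution takes over from asymmetric induction. Acid 17, of whatever enantiomeric purity, is crystallised to constant rotation as its 1-phenylethylammonium salt F5. The enantiomer of the amine is chosen so that (1R,2R,6S)-17 gives the less soluble salt. Partition between dilute HCl and EtOAc returns enantiopure 17.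

Further compounds
F1 | step 13 | 6-demethoxy analogue of 23 (7-oxo-Δ8(8a)-octalin, C1–C3 all-trans, C4a epimers) | COC(=O)[C@@H]1[C@@H](COCc2ccccc2)CC2CCC(=O)C=C2[C@H]1c1ccc(OCc2ccccc2)c(OC)c1
F2 | step 13 | 7-(trimethylsilyloxy)-6,8(8a)-diene derived from F1 | COC(=O)[C@@H]1[C@@H](COCc2ccccc2)CC2CC=C(O[Si](C)(C)C)C=C2[C@H]1c1ccc(OCc2ccccc2)c(OC)c1
F3 | step 13 | 6-hydroxy analogue of 23 (C4a and C6 epimers) | COC(=O)[C@@H]1[C@@H](COCc2ccccc2)CC2CC(O)C(=O)C=C2[C@H]1c1ccc(OCc2ccccc2)c(OC)c1
F4 | step 8 | {[(3R,4S)-4-[(benzyloxy)methyl]-3-vinylcyclohex-1-en-1-yl]oxy}trimethylsilane | C[Si](C)(C)OC1=C[C@H](C=C)[C@@H](COCc2ccccc2)CC1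
F5 | step 2 | 1-phenylethylammonium salt of 17 (the amine, a single enantiomer, is drawn without its configuration) | [O-]C(=O)[C@@H]1[C@@H](COCc2ccccc2)CCC(=O)[C@H]1c1ccc(OCc2ccccc2)c(OC)c1.CC([NH3+])c1ccccc1
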